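**Plan**
- Retrosynthetic cuts, in order: the five O–benzyl bonds; the flavanone C2–aryl bond (arylboronic acid plus a 5,7-bis(benzyloxy)chromone); the flavone C4–C4a and O1–C2 bonds of ring C (phloroglucinol plus an α-aryloxy aroylacetate); the Cα–C(aroyl) and ArO–CH2 bonds of that keto ester.
- Enabling feature: ring A of the flavone is phloroglucinol with its 5- and 7-hydroxyls unchanged, and ring C carries the aryl group on C2 and the aryloxy group on C3, so C2, C3, C4 and both substituents sit on one α-(4-bromophenoxy) aroylacetate.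
- Forward: keto ester, then flavone ring C closed on free phloroglucinol, then benzylation and bromide-to-boronic-acid exchange, then union with a separately made chromone to form the flavanone, then global debenzylation.
- Stereochemistry: the only stereocentre, flavanone C2 (S), comes from catalyst control in a rhodium-catalysed asymmetric 1,4-addition and is kept because the last step is neutral.

Key step: step 4

Assumption: the (S)-configured biaryl bisphosphine is taken to deliver the aryl group to the chromone face predicted by the accepted model for cyclic enones, which corresponds to the (2S)-flavanone; if the sense proved opposite, the (R)-ligand would be used in the same step.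

Step 1
Reactants: 1 4-bromophenol; 2 ethyl bromoacetate
Product: 3 ethyl 2-(4-bromophenoxy)acetate
Conditions: K2CO3, acetone, reflux
Reagents that add atoms: none
Why: Williamson ether synthesis, in which the phenoxide displaces bromide from the primary α-bromo ester by SN2 without competing C-alkylation.

Step 2
Reactants: 4 4-(benzyloxy)benzoic acid
Product: 5 4-(benzyloxy)benzoyl chloride
Conditions: (COCl)2, DMF (cat.), CH2Cl2, 0 °C to rt; evaporate, use crude
Reagents that add atoms: oxalyl chloride, ClC(=O)C(=O)Cl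
Why: Acid chloride formation through the catalytic Vilsmeier-type chloroiminium species, which is mild enough to leave the benzyl ether untouched.

Step 3
Reactants: 3 ethyl 2-(4-bromophenoxy)acetate; 5 4-(benzyloxy)benzoyl chloride
Product: 6 ethyl 3-[4-(benzyloxy)phenyl]-2-(4-bromophenoxy)-3-oxopropanoate (racemic, enolisable)
Conditions: 3 (2 equiv), LiN(SiMe3)2 (2 equiv), THF, −78 °C; then 5 (1 equiv), −78 to −20 °C; aq. NH4Cl
Reagents that add atoms: none
Why: Crossed Claisen-type C-acylation of a lithium ester enolate by an acyl chloride, in which the second equivalent of enolate deprotonates the more acidic β-keto ester as it forms and so stops double acylation, while the aryl bromide is inert to the amide base at low temperature.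

Step 4
Reactants: 6 ethyl 3-[4-(benzyloxy)phenyl]-2-(4-bromophenoxy)-3-oxopropanoate; 7 phloroglucinol
Product: 10 2-[4-(benzyloxy)phenyl]-3-(4-bromophenoxy)-5,7-dihydroxy-4H-chromen-4-one, via acylketene 8 (not isolated), via acylphloroglucinol diketone 9 (not isolated)
Conditions: 7 (3 equiv), neat melt, N2, 240 °C (microwave or metal bath), 10 min, no acid or base; EtOH and H2O allowed to distil off
Reagents that add atoms: none
Why: On heating, the enol form of 6 should expel ethanol to give the aroyl(aryloxy)ketene 8, which molten phloroglucinol captures at a ring carbon, directly or by O-acylation followed by acyl shift, to give the 2-acylphloroglucinol 9 and with it the flavone C4–C4a bond. An ortho hydroxyl of 9 then adds to the aroyl carbonyl in a 6-exo-trig closure and the hemiketal loses water, which forms O1–C2 and completes the pyranone ring C in a formal [3+3] annulation. The closest known reaction type is the Mentzer thermal chromone synthesis from phloroglucinol and aroylacetates, which accepts α-substituted esters, and the α-(4-bromophenoxy) ester still carries the α-hydrogen that ketene formation needs. No stereocentre is formed. The step needs chromone-over-coumarin selectivity, which the absence of acid should secure because the ring carbon then bonds to the ester-derived ketene carbon and not to the ketone, and it needs no regiocontrol because the three ring positions of 7 are equivalent. Excess 7 should keep the ketene from dimerising and prevent a second annulation, and the bromoaryl ether ring is too electron-poor to compete for the ketene.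

Step 5
Reactants: 10 2-[4-(benzyloxy)phenyl]-3-(4-bromophenoxy)-5,7-dihydroxy-4H-chromen-4-one
Product: 11 5,7-bis(benzyloxy)-2-[4-(benzyloxy)phenyl]-3-(4-bromophenoxy)-4H-chromen-4-one
Conditions: BnBr (3 equiv), K2CO3 (4 equiv), n-Bu4NI (cat.), DMF, 70 °C
Reagents that add atoms: benzyl bromide, BrCc1ccccc1
Why: Williamson O-benzylation, in which the acidic 7-hydroxyl reacts first and the chelated 5-hydroxyl follows under the warmer, excess-reagent conditions customary for perbenzylation of 5-hydroxyflavones.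

Step 6
Reactants: 11 5,7-bis(benzyloxy)-2-[4-(benzyloxy)phenyl]-3-(4-bromophenoxy)-4H-chromen-4-one
Product: 12 5,7-bis(benzyloxy)-2-[4-(benzyloxy)phenyl]-3-[4-(4,4,5,5-tetramethyl-1,3,2-dioxaborolan-2-yl)phenoxy]-4H-chromen-4-one
Conditions: B2pin2 (1.3 equiv), Pd(dppf)Cl2 (5 mol%), KOAc (3 equiv), 1,4-dioxane, 90 °C
Reagents that add atoms: bis(pinacolato)diboron, CC1(C)OB(OC1(C)C)B1OC(C)(C)C(C)(C)O1
Why: Miyaura borylation, in which the aryl bromide adds oxidatively to zerovalent palladium and the acetate-activated diboron transmetalates, conditions that tolerate aryl ethers and the flavone carbonyl.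

Step 7
Reactants: 12 5,7-bis(benzyloxy)-2-[4-(benzyloxy)phenyl]-3-[4-(4,4,5,5-tetramethyl-1,3,2-dioxaborolan-2-yl)phenoxy]-4H-chromen-4-one
Product: 13 (4-{[5,7-bis(benzyloxy)-2-[4-(benzyloxy)phenyl]-4-oxo-4H-chromen-3-yl]oxy}phenyl)boronic acid
Conditions: NaIO4 (3 equiv), NH4OAc (3 equiv), acetone/THF/H2O, rt
Reagents that add atoms: water, O
Why: Boronate hydrolysis driven by periodate glycol cleavage of the released pinacol, a standard route from aryl pinacol boronates to free boronic acids that does not affect benzyl ethers.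

Step 8
Reactants: 14 1-(2,4,6-trihydroxyphenyl)ethan-1-one (phloroacetophenone)
Product: 15 1-[2,4-bis(benzyloxy)-6-hydroxyphenyl]ethan-1-one
Conditions: BnBr (2.05 equiv), K2CO3 (2.2 equiv), DMF, 0 °C to rt
Reagents that add atoms: benzyl bromide, BrCc1ccccc1
Why: Williamson benzylation that should stop at the dibenzyl ether because the last ortho hydroxyl is hydrogen-bonded to the ketone and much less nucleophilic.

Step 9
Reactants: 15 1-[2,4-bis(benzyloxy)-6-hydroxyphenyl]ethan-1-one
Product: 17 5,7-bis(benzyloxy)-4H-chromen-4-one, via enaminone 16 (not isolated)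
Conditions: Me2NCH(OMe)2 (3 equiv), toluene, 100 °C; evaporate; then conc. aq. HCl, CH2Cl2, 40 °C
Reagents that add atoms: N,N-dimethylformamide dimethyl acetal, COC(OC)N(C)C
Why: Enaminone chromone synthesis, in which the methyl ketone condenses with the amide acetal and the phenol then closes by acid-promoted 6-endo-trig addition to the enaminone β-carbon with loss of dimethylamine.

Step 10
Reactants: 13 (4-{[5,7-bis(benzyloxy)-2-[4-(benzyloxy)phenyl]-4-oxo-4H-chromen-3-yl]oxy}phenyl)boronic acid; 17 5,7-bis(benzyloxy)-4H-chromen-4-one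
Product: 18 (2S)-5,7-bis(benzyloxy)-2-(4-{[5,7-bis(benzyloxy)-2-[4-(benzyloxy)phenyl]-4-oxo-4H-chromen-3-yl]oxy}phenyl)-2,3-dihydro-4H-chromen-4-one
Conditions: 17 (1.5 equiv), [Rh(OH)(cod)]2 (2.5 mol%), (S)-MeO-F12-BIPHEP (5.5 mol%), toluene/H2O 10:1, 40 °C
Reagents that add atoms: none
Why: Hayashi–Miyaura rhodium-catalysed asymmetric 1,4-addition, in which the aryl–rhodium species bearing the electron-poor (S)-bisphosphine (the 3,4,5-trifluorophenyl analogue of MeO-BIPHEP) inserts the disubstituted chromone C2=C3 bond from one enantiotopic face under catalyst control to set C2 as S; the tetrasubstituted flavone alkene of 13 cannot insert, and the base-free medium should avoid retro-oxa-Michael opening of the flavanone.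

Step 11
Reactants: 18 (2S)-5,7-bis(benzyloxy)-2-(4-{[5,7-bis(benzyloxy)-2-[4-(benzyloxy)phenyl]-4-oxo-4H-chromen-3-yl]oxy}phenyl)-2,3-dihydro-4H-chromen-4-one
Product: 19 (2S)-5,7-dihydroxy-2-(4-{[5,7-dihydroxy-2-(4-hydroxyphenyl)-4-oxo-4H-chromen-3-yl]oxy}phenyl)-2,3-dihydro-4H-chromen-4-one (CNP0144321.1)
Conditions: H2 (1 atm), 10% Pd/C, THF/MeOH 1:1, rt
Reagents that add atoms: none
Why: Catalytic hydrogenolysis of the five benzyl aryl ethers under neutral conditions, which should leave the diaryl ether, the tetrasubstituted flavone alkene and the chelated flavanone ketone intact and cannot epimerise C2.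

**Compound list**
1 | 4-bromophenol | Oc1ccc(Br)cc1 | starting material
2 | ethyl bromoacetate | CCOC(=O)CBr | starting material
3 | ethyl 2-(4-bromophenoxy)acetate | CCOC(=O)COc1ccc(Br)cc1 | intermediate
4 | 4-(benzyloxy)benzoic acid | OC(=O)c1ccc(OCc2ccccc2)cc1 | starting material
5 | 4-(benzyloxy)benzoyl chloride | ClC(=O)c1ccc(OCc2ccccc2)cc1 | intermediate
6 | ethyl 3-[4-(benzyloxy)phenyl]-2-(4-bromophenoxy)-3-oxopropanoate (racemic) | CCOC(=O)C(Oc1ccc(Br)cc1)C(=O)c1ccc(OCc2ccccc2)cc1 | intermediate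
7 | phloroglucinol (benzene-1,3,5-triol) | Oc1cc(O)cc(O)c1 | starting material
8 | [4-(benzyloxy)benzoyl](4-bromophenoxy)ketene, formed in the flask | O=C=C(Oc1ccc(Br)cc1)C(=O)c1ccc(OCc2ccccc2)cc1 | intermediate
9 | 1-[4-(benzyloxy)phenyl]-2-(4-bromophenoxy)-3-(2,4,6-trihydroxyphenyl)propane-1,3-dione, formed in the flask | O=C(c1ccc(OCc2ccccc2)cc1)C(Oc1ccc(Br)cc1)C(=O)c1c(O)cc(O)cc1O | intermediate
10 | 2-[4-(benzyloxy)phenyl]-3-(4-bromophenoxy)-5,7-dihydroxy-4H-chromen-4-one | O=c1c(Oc2ccc(Br)cc2)c(-c2ccc(OCc3ccccc3)cc2)oc2cc(O)cc(O)c12 | intermediate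
11 | 5,7-bis(benzyloxy)-2-[4-(benzyloxy)phenyl]-3-(4-bromophenoxy)-4H-chromen-4-one | O=c1c(Oc2ccc(Br)cc2)c(-c2ccc(OCc3ccccc3)cc2)oc2cc(OCc3ccccc3)cc(OCc3ccccc3)c12 | intermediate
12 | 5,7-bis(benzyloxy)-2-[4-(benzyloxy)phenyl]-3-[4-(4,4,5,5-tetramethyl-1,3,2-dioxaborolan-2-yl)phenoxy]-4H-chromen-4-one | O=c1c(Oc2ccc(B3OC(C)(C)C(C)(C)O3)cc2)c(-c2ccc(OCc3ccccc3)cc2)oc2cc(OCc3ccccc3)cc(OCc3ccccc3)c12 | intermediate
13 | (4-{[5,7-bis(benzyloxy)-2-[4-(benzyloxy)phenyl]-4-oxo-4H-chromen-3-yl]oxy}phenyl)boronic acid | O=c1c(Oc2ccc(B(O)O)cc2)c(-c2ccc(OCc3ccccc3)cc2)oc2cc(OCc3ccccc3)cc(OCc3ccccc3)c12 | intermediate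
14 | 1-(2,4,6-trihydroxyphenyl)ethan-1-one (phloroacetophenone) | CC(=O)c1c(O)cc(O)cc1O | starting material
15 | 1-[2,4-bis(benzyloxy)-6-hydroxyphenyl]ethan-1-one | CC(=O)c1c(O)cc(OCc2ccccc2)cc1OCc1ccccc1 | intermediate
16 | (E)-1-[2,4-bis(benzyloxy)-6-hydroxyphenyl]-3-(dimethylamino)prop-2-en-1-one, formed in the flask | CN(C)/C=C/C(=O)c1c(O)cc(OCc2ccccc2)cc1OCc1ccccc1 | intermediate
17 | 5,7-bis(benzyloxy)-4H-chromen-4-one | O=c1ccoc2cc(OCc3ccccc3)cc(OCc3ccccc3)c12 | intermediate
18 | (2S)-5,7-bis(benzyloxy)-2-(4-{[5,7-bis(benzyloxy)-2-[4-(benzyloxy)phenyl]-4-oxo-4H-chromen-3-yl]oxy}phenyl)-2,3-dihydro-4H-chromen-4-one | O=C1C[C@@H](c2ccc(Oc3c(-c4ccc(OCc5ccccc5)cc4)oc4cc(OCc5ccccc5)cc(OCc5ccccc5)c4c3=O)cc2)Oc2cc(OCc3ccccc3)cc(OCc3ccccc3)c21 | intermediate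
19 | (2S)-5,7-dihydroxy-2-(4-{[5,7-dihydroxy-2-(4-hydroxyphenyl)-4-oxo-4H-chromen-3-yl]oxy}phenyl)-2,3-dihydro-4H-chromen-4-one | O=C1C[C@@H](c2ccc(Oc3c(-c4ccc(O)cc4)oc4cc(O)cc(O)c4c3=O)cc2)Oc2cc(O)cc(O)c21 | target

**Step count**
Total: 11 steps. Longest linear sequence: 8 steps (steps 1, 3, 4, 5, 6, 7, 10, 11).

**Steps most likely to fail**

Step 4 (thermal annulation). The α-aryloxy keto ester may decompose or dimerise through its ketene faster than phloroglucinol captures it. Benzyl transfer to the electron-rich triol may set in at 240 °C, or closure may begin at the ketone and lead toward the coumarin. The fallback builds the same flavone by Hoesch acylation and Allan–Robinson condensation, setting out from 1, 7, 4 and 5 and returning at 10. Alkylation of 1 with chloroacetonitrile (K2CO3, acetone) should give 2-(4-bromophenoxy)acetonitrile F1. Hoesch acylation of 7 with F1 (ZnCl2, HCl gas, Et2O, 0 °C, then hot water) should give 2-(4-bromophenoxy)-1-(2,4,6-trihydroxyphenyl)ethan-1-one F2. Acid 4 and chloride 5 (pyridine, CH2Cl2) should give 4-(benzyloxy)benzoic anhydride F3. Heating F2 with F3 and Et3N at 160 °C should give the O-aroylated flavone, mainly 2-[4-(benzyloxy)phenyl]-3-(4-bromophenoxy)-5-hydroxy-4-oxo-4H-chromen-7-yl 4-(benzyloxy)benzoate F4. Brief KOH treatment in aqueous EtOH should cleave the ester and deliver 10.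

Step 10 (asymmetric 1,4-addition). Protodeboronation of the valuable boronic acid may outrun insertion, facial discrimination may be incomplete, or the enantiomeric purity may erode through reversible ring opening of the flavanone. The fallback is a chalcone route with resolution that needs no boron reagent, setting out from 11 and 15 and returning at 18. Reductive carbonylation of 11 (Pd(OAc)2, 1,4-bis(diphenylphosphino)butane, N-formylsaccharin, Et3SiH, Na2CO3, DMF, 80 °C) should give 4-{[5,7-bis(benzyloxy)-2-[4-(benzyloxy)phenyl]-4-oxo-4H-chromen-3-yl]oxy}benzaldehyde F5. Claisen–Schmidt condensation of F5 with 15 (KOH, EtOH/THF, rt) should give (E)-1-[2,4-bis(benzyloxy)-6-hydroxyphenyl]-3-(4-{[5,7-bis(benzyloxy)-2-[4-(benzyloxy)phenyl]-4-oxo-4H-chromen-3-yl]oxy}phenyl)prop-2-en-1-one F6. Oxa-Michael ring closure (NaOAc, EtOH/THF, reflux) should give racemic 5,7-bis(benzyloxy)-2-(4-{[5,7-bis(benzyloxy)-2-[4-(benzyloxy)phenyl]-4-oxo-4H-chromen-3-yl]oxy}phenyl)-2,3-dihydro-4H-chromen-4-one F7. Preparative HPLC on a chiral stationary phase should separate 18 from the (2R)-enantiomer of 18 F8.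

Step 3 (enolate acylation). O-acylation of the enolate, double acylation or self-condensation of the aryloxyacetate may consume the acid chloride. The fallback reverses the polarity at the α-carbon, setting out from 5 and 1 and returning at 6. Magnesium-mediated acylation of potassium ethyl malonate with 5 (MgCl2, Et3N, MeCN, decarboxylation on acidic work-up) should give ethyl 3-[4-(benzyloxy)phenyl]-3-oxopropanoate F9. Chlorination with SO2Cl2 (CH2Cl2, 0 °C) should give ethyl 3-[4-(benzyloxy)phenyl]-2-chloro-3-oxopropanoate F10. Displacement of chloride by 1 (K2CO3, acetone, rt) should give 6.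

**Further compounds**
F1 | step 4 | 2-(4-bromophenoxy)acetonitrile | N#CCOc1ccc(Br)cc1
F2 | step 4 | 2-(4-bromophenoxy)-1-(2,4,6-trihydroxyphenyl)ethan-1-one | O=C(COc1ccc(Br)cc1)c1c(O)cc(O)cc1O
F3 | step 4 | 4-(benzyloxy)benzoic anhydride | O=C(OC(=O)c1ccc(OCc2ccccc2)cc1)c1ccc(OCc2ccccc2)cc1
F4 | step 4 | 2-[4-(benzyloxy)phenyl]-3-(4-bromophenoxy)-5-hydroxy-4-oxo-4H-chromen-7-yl 4-(benzyloxy)benzoate | O=C(Oc1cc(O)c2c(c1)oc(-c1ccc(OCc3ccccc3)cc1)c(Oc1ccc(Br)cc1)c2=O)c1ccc(OCc2ccccc2)cc1
F5 | step 10 | 4-{[5,7-bis(benzyloxy)-2-[4-(benzyloxy)phenyl]-4-oxo-4H-chromen-3-yl]oxy}benzaldehyde | O=Cc1ccc(Oc2c(-c3ccc(OCc4ccccc4)cc3)oc3cc(OCc4ccccc4)cc(OCc4ccccc4)c3c2=O)cc1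
F6 | step 10 | (E)-1-[2,4-bis(benzyloxy)-6-hydroxyphenyl]-3-(4-{[5,7-bis(benzyloxy)-2-[4-(benzyloxy)phenyl]-4-oxo-4H-chromen-3-yl]oxy}phenyl)prop-2-en-1-one | O=C(/C=C/c1ccc(Oc2c(-c3ccc(OCc4ccccc4)cc3)oc3cc(OCc4ccccc4)cc(OCc4ccccc4)c3c2=O)cc1)c1c(O)cc(OCc2ccccc2)cc1OCc1ccccc1
F7 | step 10 | racemic 5,7-bis(benzyloxy)-2-(4-{[5,7-bis(benzyloxy)-2-[4-(benzyloxy)phenyl]-4-oxo-4H-chromen-3-yl]oxy}phenyl)-2,3-dihydro-4H-chromen-4-one | O=C1CC(c2ccc(Oc3c(-c4ccc(OCc5ccccc5)cc4)oc4cc(OCc5ccccc5)cc(OCc5ccccc5)c4c3=O)cc2)Oc2cc(OCc3ccccc3)cc(OCc3ccccc3)c21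
F8 | step 10 | (2R)-enantiomer of 18 | O=C1C[C@H](c2ccc(Oc3c(-c4ccc(OCc5ccccc5)cc4)oc4cc(OCc5ccccc5)cc(OCc5ccccc5)c4c3=O)cc2)Oc2cc(OCc3ccccc3)cc(OCc3ccccc3)c21
F9 | step 3 | ethyl 3-[4-(benzyloxy)phenyl]-3-oxopropanoate | CCOC(=O)CC(=O)c1ccc(OCc2ccccc2)cc1
F10 | step 3 | ethyl 3-[4-(benzyloxy)phenyl]-2-chloro-3-oxopropanoate | CCOC(=O)C(Cl)C(=O)c1ccc(OCc2ccccc2)cc1
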